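## The problem

The target **23**, methyl 2-[(3R,5S)-3,5-dimethyl-5-[(2R)-2-methyl-8-phenyloctyl]-1,2-dioxolan-3-yl]acetate, has one ring, a 1,2-dioxolane (O1, O2, C3, C4, C5). It is numbered here with the ester carbon as C1 and the chain running C6 to C13, the phenyl ring on C13. Both C–O carbons are fully substituted: C3 holds a methyl group and the CH2CO2Me arm, C5 a methyl group and the chain, with the arm and the chain on opposite faces. A third stereocentre, C7, is a methyl-branched CH in the chain. C7 can be bought but is too flexible to bias C5, and C3 and C5 can inform each other only through the ring, so at least one of them must be set absolutely and independently. A tertiary C–OO bond can be made with control only by opening a strained ether, or without control by radical oxygenation. Once the O–O bond exists, hydrogenation, phosphines, low-valent metals and hydride reagents are excluded (so benzyl ethers are useless late), and the β-peroxy ester opens by β-elimination in base, so the ester must come last under neutral conditions. The enabling feature is the 1,3 placement of the two ring oxygens on the tertiary carbons C3 and C5: tertiary peroxyl radicals there have no α-hydrogen, cannot disproportionate and can only couple, so O1–O2 can be the last ring bond formed with all three carbon stereocentres already in place.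

## Retrosynthesis

**C1 oxidation level (23 ⇐ 22 ⇐ 20).** No skeletal bond is cut. The ester is traced to acid **22** and to the primary alcohol **20**. Carrying C1 as an alcohol keeps the base-labile β-peroxy carbonyl out of every earlier step. The forward steps must be an oxidation that tolerates a dialkyl peroxide and a neutral methylation.

**O1–O2 (20 ⇐ 18).** The ring is opened at the peroxide bond to the 1,3-bis(hydroperoxide) **18**. The neighbouring cuts, O–C3 or O–C5, would each force a ring-forming substitution or addition at a quaternary carbon in the last ring step. The O–O cut touches no carbon, so C3, C5 and C7 arrive finished. The precursor is acyclic, and its two C–O bonds can be installed one at a time by different chemistry. The forward reaction must oxidise two OOH groups in the presence of a primary OH and make the alkoxyl radical pair recombine faster than it fragments.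

**C5–O (18 ⇐ 17 ⇐ 16 ⇐ 15).** The C5 hydroperoxide is removed to a C5 methylene alkene. Radical hydrosilylperoxidation puts hydrogen on the terminal CH2 (which becomes the C5 methyl) and oxygen on C5, so the methyl never has to be unmasked next to a peroxide. The C3 hydroperoxide and the alcohol of **15** are masked as triethylsilyl groups (**16**), so that one fluoride treatment of **17** frees all three. The precursor **15** has one peroxide and two stereocentres. The forward reaction gives no facial control at C5; **18** must be separated from its C5 epimer, and this is the accepted price of the plan.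

**C3–O (15 ⇐ 14).** The C3–OOH bond is cut back to the oxetane **14**, whose ring oxygen sits on C3 with the opposite configuration. This is preferred over radical oxygenation of a C3 methylene, which would leave C3 uncontrolled and double the number of isomers. The precursor has no peroxide. The forward reaction must open the oxetane at the tertiary carbon by H2O2 with inversion and without ionisation.

**C1–C2 and C1–O (14 ⇐ 13 ⇐ 12).** The oxetane is contracted to the 2,2-disubstituted epoxide **13**, with C1 supplied as a sulfoxonium methylide carbon; **13** comes from the hydroxy tosylate **12** by base. A 1,3-diol made by asymmetric epoxidation of a 3-methylalk-2-en-1-ol and hydride opening was weighed against this. It needs a skipped dienol that is itself several steps away. The ring expansion adds C1 in one operation and does not touch C3.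

**C4–C5 (12 ⇐ 11 + 10; 10 ⇐ 9; 11 ⇐ 8).** Cutting C4–C5 separates an alkenyl Grignard reagent **11** (from bromide **8**) from the epoxy tosylate **10**, made in one step from (R)-2-methylglycidol **9**. The alternative cut C3–C4 (allyl metal plus methyl ketone) was rejected because no reagent distinguishes a methyl from a 2-oxyethyl group on a ketone. Here C3 is bought and no bond to it is made or broken. The forward reaction must attack the epoxide CH2 and leave the neopentyl-type tosylate alone.

**C5–Br and C5–C6 (8 ⇐ 6 ⇐ 5 ⇐ 4).** The 2-bromoalkene is traced to the terminal alkyne **6** (Markovnikov addition of H–Br by bromoboration) and the alkyne to iodide **5** and alcohol **4**. This places the 1,1-disubstituted alkene carbon C5 directly on C6 without a ketone methylenation. The forward reactions are standard; only the displacement at a β-branched primary iodide needs care.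

**C8–C9 (4 ⇐ 3 + 2; 3 ⇐ 1).** The chain is cut next to the stereocentre-bearing fragment, giving Grignard reagent **3** from bromide **1** and the bromo alcohol **2**. C7 is taken from **2** and is never touched again.

## Roads not taken

**Alternative 1:** Peroxycarbenium–alkene [3+2] annulation, cutting C4–C5 and O–C3.
- **Forward step.** SnCl4 would ionise the silylperoxy ketal triethyl{[(4R)-2-methoxy-4-methyl-10-phenyldecan-2-yl]peroxy}silane A2. The CH2 of tert-butyl[(3-methylbut-3-en-1-yl)oxy]diphenylsilane A3 would attack C5, and the silylperoxy oxygen would capture the C3 cation, giving tert-butyl{2-[(3S,5S)-3,5-dimethyl-5-[(2R)-2-methyl-8-phenyloctyl]-1,2-dioxolan-3-yl]ethoxy}diphenylsilane A1.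
- **Merits.** It is convergent and forms two bonds and the ring at once. A2 is a few operations from alkyne **6**, and the whole route would be about four steps shorter than the chosen one, without stoichiometric lead.
- **Weak points.** The peroxycarbenium carbon C5 is planar and C7 cannot bias it. The cis/trans outcome at C3 depends on telling a methyl from a CH2R group on C5, so all four C3/C5 stereoisomers are expected. One of them differs from A1 only in its relation to the remote C7, the hardest kind of isomer to remove.
- **Comparison.** This road is shorter and more convergent. The chosen plan sets against it a bought, stereospecifically transferred C3, which leaves a single 3,5-syn/anti pair to separate.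

**Alternative 2:** Catalytic asymmetric hydroperoxidation of an enone, cutting O–C5 and the hemiketal O–C3.
- **Forward step.** H2O2 would add to C5 of (3E,6R)-4,6-dimethyl-12-phenyldodec-3-en-2-one A5 under a 9-amino-9-deoxy-epi-cinchona salt, and the hydroperoxide would close on the C3 carbonyl to give (5S)-3,5-dimethyl-5-[(2R)-2-methyl-8-phenyloctyl]-1,2-dioxolan-3-ol A4. Lewis-acid ionisation at C3 and capture by an acetate silyl ketene acetal would then give the ester directly.
- **Merits.** It is the only plan that sets C5 by a catalyst, with either configuration available from pseudoenantiomeric catalysts. It is the shortest route and needs no alcohol oxidation.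
- **Weak points.** A5 is a β,β-disubstituted enone. Iminium-mediated conjugate addition that creates a quaternary C–OO centre lies outside the reliable range of this catalysis, and E/Z scrambling through the dienamine would erode selectivity. C3 is then set against a C5 whose two substituents differ little in size.
- **Comparison.** Its strength and weakness mirror the chosen plan: it controls C5 and leaves C3, where the chosen plan controls C3 and leaves C5. The chosen plan sets against it that its uncontrolled step is certain to give the right constitution on a 1,1-disubstituted alkene, while the controlling step of this road may not work on this substitution pattern.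

**Alternative 3:** Iodocyclisation of the C3 hydroperoxide onto the C5 methylene, cutting O–C5 only.
- **Forward step.** N-Iodosuccinimide would activate the alkene of **15**, and the hydroperoxide would close 5-exo on C5 to give 2-[(3S,5S)-5-(iodomethyl)-3-methyl-5-[(2R)-2-methyl-8-phenyloctyl]-1,2-dioxolan-3-yl]ethanol A6. Replacing iodine by hydrogen would give **20**.
- **Merits.** It shares steps 1 to 8 and reaches **20** in two steps where the chosen plan needs four. It needs no second hydroperoxide and no lead. In step count and in handling of peroxides it is the better road.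
- **Weak points.** Facial selectivity at C5 is no better founded than in the chosen plan. The C1 hydroxyl competes for the iodonium ion by closing a six-membered ether, and protecting it returns the saved steps. The CH2I group of A6 is neopentyl-like and sits beside the O–O bond: hydride displacement is blocked, and radical reduction passes through a β-peroxyalkyl radical that attacks the peroxide oxygen and destroys the ring.
- **Comparison.** The chosen plan sets against the shorter count that the C5 methyl is delivered as a methyl, with no reduction ever needed next to the peroxide.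

Key step: step 12

Assumption: (R)-2-methylglycidol **9** is used at the enantiomeric purity of the commercial material, which caps the purity at C3; every numbered step, one-pot sequences included, is counted as one step.

## Route

Step 1
Reactants: 1 (5-bromopentyl)benzene; 2 (2S)-3-bromo-2-methylpropan-1-ol
Product: 4 (2R)-2-methyl-8-phenyloctan-1-ol, via (5-phenylpentyl)magnesium bromide 3 (not isolated)
Conditions: 1, Mg, THF, 40 °C; then 2 (0.4 equiv relative to 3), Li2CuCl4 (3 mol%), THF/NMP, −10 °C → rt; aq. NH4Cl
Reagents that add atoms: none
Why: Copper-catalysed sp3–sp3 cross-coupling of a primary Grignard reagent with a primary bromide; the first equivalent of 3 turns the hydroxyl of 2 into its magnesium alkoxide, which is tolerated. C7 of the target is carried over untouched from 2 (S becomes R only because bromine is replaced by carbon).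

Step 2
Reactants: 4 (2R)-2-methyl-8-phenyloctan-1-ol
Product: 5 [(7R)-8-iodo-7-methyloctyl]benzene
Conditions: I2, PPh3, imidazole, CH2Cl2, 0 °C → rt
Reagents that add atoms: iodine, II
Why: Appel-type iodination of a primary alcohol through the alkoxyphosphonium iodide; the adjacent stereocentre is not involved.

Step 3
Reactants: 5 [(7R)-8-iodo-7-methyloctyl]benzene
Product: 6 [(7R)-7-methyldec-9-yn-1-yl]benzene
Conditions: LiC≡CH·H2NCH2CH2NH2, DMSO, 10 °C → rt
Reagents that add atoms: lithium acetylide–ethylenediamine complex, [Li]C#C.NCCN
Why: SN2 alkylation of lithium acetylide by a primary iodide in a dipolar aprotic solvent, a standard route to terminal alkynes that works for β-branched primary halides; it forms the C5–C6 bond.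

Step 4
Reactants: 6 [(7R)-7-methyldec-9-yn-1-yl]benzene
Product: 8 [(7R)-9-bromo-7-methyldec-9-en-1-yl]benzene, via bromoalkenylborane 7 (not isolated)
Conditions: B-bromo-9-BBN, CH2Cl2, 0 °C; then AcOH, 0 °C → rt
Reagents that add atoms: B-bromo-9-borabicyclo[3.3.1]nonane, BrB1C2CCCC1CCC2
Why: Bromoboration of a terminal alkyne places bromine on the internal carbon and boron on the terminal one (cis addition); protonolysis of the C–B bond by acetic acid gives the 2-bromo-1-alkene, the net Markovnikov addition of HBr.

Step 5
Reactants: 9 [(2R)-2-methyloxiran-2-yl]methanol ((R)-2-methylglycidol)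
Product: 10 [(2S)-2-methyloxiran-2-yl]methyl 4-methylbenzenesulfonate
Conditions: TsCl, Et3N, DMAP (cat.), CH2Cl2, 0 °C
Reagents that add atoms: 4-methylbenzenesulfonyl chloride, Cc1ccc(cc1)S(Cl)(=O)=O
Why: Sulfonylation of a primary alcohol; the stereocentre is untouched (R becomes S only through the change in substituent priority).

Step 6
Reactants: 8 [(7R)-9-bromo-7-methyldec-9-en-1-yl]benzene; 10 [(2S)-2-methyloxiran-2-yl]methyl 4-methylbenzenesulfonate
Product: 12 (2S,6R)-2-hydroxy-2,6-dimethyl-4-methylidene-12-phenyldodecyl 4-methylbenzenesulfonate, via alkenylmagnesium bromide 11 (not isolated)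
Conditions: 8, Mg, THF, rt → 40 °C; then CuI (10 mol%), 10 (1.2 equiv), THF, −40 °C; cold aq. NH4Cl
Reagents that add atoms: none
Why: Copper-catalysed opening of a 2,2-disubstituted epoxide by an alkenyl Grignard reagent at the unsubstituted CH2, forming C4–C5; the neopentyl-type tosylate is displaced far more slowly, and a cold quench keeps the magnesium alkoxide from closing onto it. No bond to the quaternary carbon (C3 of the target) is made or broken.

Step 7
Reactants: 12 (2S,6R)-2-hydroxy-2,6-dimethyl-4-methylidene-12-phenyldodecyl 4-methylbenzenesulfonate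
Product: 14 (2S)-2-methyl-2-[(4R)-4-methyl-2-methylidene-10-phenyldecyl]oxetane, via epoxide 13 (not isolated)
Conditions: KOtBu (1.1 equiv), t-BuOH, rt; then Me3S(O)I (3 equiv), KOtBu (3 equiv), t-BuOH, 50 °C
Reagents that add atoms: trimethylsulfoxonium iodide, C[S+](C)(C)=O.[I-]
Why: The alkoxide displaces the tosylate to give epoxide 13; Corey–Chaykovsky-type ring expansion follows, in which dimethylsulfoxonium methylide opens the epoxide at its CH2 and the resulting alkoxide displaces dimethyl sulfoxide (4-exo-tet). The quaternary stereocentre is a spectator throughout, so its configuration is retained.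

Step 8
Reactants: 14 (2S)-2-methyl-2-[(4R)-4-methyl-2-methylidene-10-phenyldecyl]oxetane
Product: 15 (3R,7R)-3-hydroperoxy-3,7-dimethyl-5-methylidene-13-phenyltridecan-1-ol
Conditions: anhydrous H2O2 in Et2O (10 equiv), TMSOTf (20 mol%), Et2O, −78 → −20 °C
Reagents that add atoms: hydrogen peroxide, OO
Why: Lewis-acid-promoted perhydrolysis of a 2,2-disubstituted oxetane: the silyl-activated ring is opened by H2O2 at the tertiary carbon in an SN2-like, ion-pair displacement. C3 is set here by inversion of the oxetane carbon, and the released oxygen becomes the C1 hydroxyl.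

Step 9
Reactants: 15 (3R,7R)-3-hydroperoxy-3,7-dimethyl-5-methylidene-13-phenyltridecan-1-ol
Product: 16 (3R,7R)-3,7-dimethyl-5-methylidene-13-phenyl-1-[(triethylsilyl)oxy]-3-[(triethylsilyl)peroxy]tridecane
Conditions: Et3SiCl (2.4 equiv), imidazole, DMAP (cat.), DMF, 0 °C
Reagents that add atoms: chlorotriethylsilane, CC[Si](Cl)(CC)CC
Why: Silylation of the alcohol and of the more acidic hydroperoxide; masking the OOH group stops cobalt from turning it into a peroxyl radical that would add 6-endo to the C5 alkene in the next step.

Step 10
Reactants: 16 (3R,7R)-3,7-dimethyl-5-methylidene-13-phenyl-1-[(triethylsilyl)oxy]-3-[(triethylsilyl)peroxy]tridecane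
Product: 17 (3S,7R)-3,5,7-trimethyl-13-phenyl-1-[(triethylsilyl)oxy]-3,5-bis[(triethylsilyl)peroxy]tridecane (both C5 epimers)
Conditions: Co(acac)2 (10 mol%), Et3SiH (3 equiv), O2 (1 atm), ClCH2CH2Cl, rt
Reagents that add atoms: dioxygen, O=O; triethylsilane, CC[SiH](CC)CC
Why: Mukaiyama–Isayama hydrosilylperoxidation: a cobalt hydride transfers hydrogen to the terminal CH2, the tertiary C5 radical is trapped by O2 and the peroxyl group is silylated, so regiochemistry is Markovnikov. The planar C5 radical is trapped on either face with no useful bias from C3 or C7, so C5 is formed as both epimers (C3 is unchanged; its descriptor becomes S only because C4 now outranks C2).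

Step 11
Reactants: 17 (3S,7R)-3,5,7-trimethyl-13-phenyl-1-[(triethylsilyl)oxy]-3,5-bis[(triethylsilyl)peroxy]tridecane (both C5 epimers)
Product: 18 (3S,5S,7R)-3,5-dihydroperoxy-3,5,7-trimethyl-13-phenyltridecan-1-ol
Conditions: HF·pyridine, pyridine, THF, 0 °C → rt; chromatography on SiO2
Reagents that add atoms: none
Why: Fluoride cleaves the silyl ether and both silyl peroxides in one operation without touching the O–O bonds. The 3,5-syn/anti pair of acyclic bis(hydroperoxides) should differ enough in hydrogen bonding for 18 to be separated at this stage from its C5 epimer by chromatography.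

Step 12
Reactants: 18 (3S,5S,7R)-3,5-dihydroperoxy-3,5,7-trimethyl-13-phenyltridecan-1-ol
Product: 20 2-[(3S,5S)-3,5-dimethyl-5-[(2R)-2-methyl-8-phenyloctyl]-1,2-dioxolan-3-yl]ethanol, via cyclic tetroxide 19 (not isolated)
Conditions: Pb(OAc)4 (1.05 equiv), CH2Cl2, −40 → −10 °C
Reagents that add atoms: none
Why: The two hydroperoxide groups exchange for acetate on Pb(OAc)4, and homolysis of the Pb–OO bonds (tetravalent to divalent lead) releases two tertiary peroxyl radicals held 1,3 to each other. They combine head to head to the seven-membered cyclic tetroxide 19, which loses O2 and leaves a tethered pair of tertiary alkoxyl radicals that collapse to the O–O bond. The closest known reaction is the lead tetraacetate oxidation of 2,4-dimethylpentane-2,4-diyl bis(hydroperoxide) to 3,3,5,5-tetramethyl-1,2-dioxolane, applied here to an unsymmetrical, hydroxyl-bearing substrate. The five-membered ring closes by radical–radical recombination at oxygen, a net contraction of the tetroxide ring, and not by attack on carbon. No stereocentre is formed and no bond to C3, C5 or C7 is broken, so the configuration of 18 passes into 20. The step needs chemoselectivity for OOH over the primary OH, which rests on the much faster ligand exchange of hydroperoxides at lead, one equivalent of oxidant and low temperature. It also needs recombination to outrun β-scission and 1,5-hydrogen transfer of the alkoxyl radicals, which the tether, the absence of α-hydrogens and the low temperature favour.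

Step 13
Reactants: 20 2-[(3S,5S)-3,5-dimethyl-5-[(2R)-2-methyl-8-phenyloctyl]-1,2-dioxolan-3-yl]ethanol
Product: 22 2-[(3R,5S)-3,5-dimethyl-5-[(2R)-2-methyl-8-phenyloctyl]-1,2-dioxolan-3-yl]acetic acid, via aldehyde 21 (not isolated)
Conditions: TEMPO (20 mol%), PhI(OAc)2 (2.2 equiv), MeCN/H2O 1:1, rt
Reagents that add atoms: water, O
Why: Oxoammonium-mediated oxidation of a primary alcohol to the aldehyde, whose hydrate is oxidised further to the acid in the same pot; the medium is weakly acidic, so the dialkyl peroxide and the β-peroxy carbonyl are not exposed to base. C3 is unchanged (its descriptor becomes R because the carboxymethyl arm now outranks C4).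

Step 14
Reactants: 22 2-[(3R,5S)-3,5-dimethyl-5-[(2R)-2-methyl-8-phenyloctyl]-1,2-dioxolan-3-yl]acetic acid
Product: 23 methyl 2-[(3R,5S)-3,5-dimethyl-5-[(2R)-2-methyl-8-phenyloctyl]-1,2-dioxolan-3-yl]acetate
Conditions: TMSCHN2, toluene/MeOH 4:1, 0 °C
Reagents that add atoms: trimethylsilyldiazomethane, C[Si](C)(C)C=[N+]=[N-]
Why: Methyl esterification of a carboxylic acid by trimethylsilyldiazomethane in methanol; the conditions are neutral and base-free, so β-elimination of the peroxide cannot start.

## Compound list

1 | (5-bromopentyl)benzene | BrCCCCCc1ccccc1 | starting material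
2 | (2S)-3-bromo-2-methylpropan-1-ol | OC[C@H](C)CBr | starting material
3 | (5-phenylpentyl)magnesium bromide | Br[Mg]CCCCCc1ccccc1 | intermediate (not isolated)
4 | (2R)-2-methyl-8-phenyloctan-1-ol | OC[C@H](C)CCCCCCc1ccccc1 | intermediate
5 | [(7R)-8-iodo-7-methyloctyl]benzene | IC[C@H](C)CCCCCCc1ccccc1 | intermediate
6 | [(7R)-7-methyldec-9-yn-1-yl]benzene | C#CC[C@H](C)CCCCCCc1ccccc1 | intermediate
7 | 9-[(1Z,4R)-2-bromo-4-methyl-10-phenyldec-1-en-1-yl]-9-borabicyclo[3.3.1]nonane | Br/C(C[C@H](C)CCCCCCc1ccccc1)=C\B1C2CCCC1CCC2 | intermediate (not isolated)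
8 | [(7R)-9-bromo-7-methyldec-9-en-1-yl]benzene | C=C(Br)C[C@H](C)CCCCCCc1ccccc1 | intermediate
9 | [(2R)-2-methyloxiran-2-yl]methanol ((R)-2-methylglycidol) | OC[C@]1(C)CO1 | starting material
10 | [(2S)-2-methyloxiran-2-yl]methyl 4-methylbenzenesulfonate | Cc1ccc(cc1)S(=O)(=O)OC[C@]1(C)CO1 | intermediate
11 | [(4R)-4-methyl-10-phenyldec-1-en-2-yl]magnesium bromide | C=C([Mg]Br)C[C@H](C)CCCCCCc1ccccc1 | intermediate (not isolated)
12 | (2S,6R)-2-hydroxy-2,6-dimethyl-4-methylidene-12-phenyldodecyl 4-methylbenzenesulfonate | Cc1ccc(cc1)S(=O)(=O)OC[C@](O)(C)CC(=C)C[C@H](C)CCCCCCc1ccccc1 | intermediate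
13 | (2S)-2-methyl-2-[(4R)-4-methyl-2-methylidene-10-phenyldecyl]oxirane | C1[C@](O1)(C)CC(=C)C[C@H](C)CCCCCCc2ccccc2 | intermediate (not isolated)
14 | (2S)-2-methyl-2-[(4R)-4-methyl-2-methylidene-10-phenyldecyl]oxetane | C1C[C@](O1)(C)CC(=C)C[C@H](C)CCCCCCc2ccccc2 | intermediate
15 | (3R,7R)-3-hydroperoxy-3,7-dimethyl-5-methylidene-13-phenyltridecan-1-ol | OCC[C@@](OO)(C)CC(=C)C[C@H](C)CCCCCCc1ccccc1 | intermediate
16 | (3R,7R)-3,7-dimethyl-5-methylidene-13-phenyl-1-[(triethylsilyl)oxy]-3-[(triethylsilyl)peroxy]tridecane | CC[Si](CC)(CC)OCC[C@@](OO[Si](CC)(CC)CC)(C)CC(=C)C[C@H](C)CCCCCCc1ccccc1 | intermediate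
17 | (3S,7R)-3,5,7-trimethyl-13-phenyl-1-[(triethylsilyl)oxy]-3,5-bis[(triethylsilyl)peroxy]tridecane, both C5 epimers | CC[Si](CC)(CC)OCC[C@@](OO[Si](CC)(CC)CC)(C)CC(C)(OO[Si](CC)(CC)CC)C[C@H](C)CCCCCCc1ccccc1 | intermediate
18 | (3S,5S,7R)-3,5-dihydroperoxy-3,5,7-trimethyl-13-phenyltridecan-1-ol | OCC[C@@](OO)(C)C[C@](C)(C[C@H](C)CCCCCCc1ccccc1)OO | intermediate
19 | 2-[(5S,7S)-5,7-dimethyl-7-[(2R)-2-methyl-8-phenyloctyl]-1,2,3,4-tetroxepan-5-yl]ethanol | OCC[C@@]1(C)C[C@](C)(C[C@H](C)CCCCCCc2ccccc2)OOOO1 | intermediate (not isolated)
20 | 2-[(3S,5S)-3,5-dimethyl-5-[(2R)-2-methyl-8-phenyloctyl]-1,2-dioxolan-3-yl]ethanol | OCC[C@@]1(C)C[C@](C)(C[C@H](C)CCCCCCc2ccccc2)OO1 | intermediate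
21 | 2-[(3R,5S)-3,5-dimethyl-5-[(2R)-2-methyl-8-phenyloctyl]-1,2-dioxolan-3-yl]acetaldehyde | O=CC[C@@]1(C)C[C@](C)(C[C@H](C)CCCCCCc2ccccc2)OO1 | intermediate (not isolated)
22 | 2-[(3R,5S)-3,5-dimethyl-5-[(2R)-2-methyl-8-phenyloctyl]-1,2-dioxolan-3-yl]acetic acid | OC(=O)C[C@@]1(C)C[C@](C)(C[C@H](C)CCCCCCc2ccccc2)OO1 | intermediate
23 | methyl 2-[(3R,5S)-3,5-dimethyl-5-[(2R)-2-methyl-8-phenyloctyl]-1,2-dioxolan-3-yl]acetate | COC(=O)C[C@@]1(C)C[C@](C)(C[C@H](C)CCCCCCc2ccccc2)OO1 | target

## Step count and least certain steps

Total: 14 steps. Longest linear sequence: 13 steps (steps 1 to 4 and 6 to 14, from 1 and 2); step 5 is a one-step side branch.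

**Step 12 (key step).**
- **Risk.** The alkoxyl radical pair may escape recombination by β-scission or 1,5-hydrogen transfer, and the primary hydroxyl may compete with the hydroperoxides for ligand exchange at lead and be oxidised. The reaction has only been shown on a symmetrical, unfunctionalised bis(hydroperoxide).
- **Fallback.** It sets out from oxetane 14 and comes back at 20; the last ring bond becomes O–C3 instead of O–O. Hydrosilylperoxidation of 14 under the conditions of step 10 would give triethyl({(4R)-2,4-dimethyl-1-[(2R)-2-methyloxetan-2-yl]-10-phenyldecan-2-yl}peroxy)silane F1 as both C5 epimers (the oxetane carbon is unchanged; its descriptor alters with the new oxygen on the side chain). HF·pyridine would free (4R)-2,4-dimethyl-1-[(2R)-2-methyloxetan-2-yl]-10-phenyldecan-2-yl hydroperoxide F2. Catalytic TMSOTf in CH2Cl2 at −78 °C would then let the hydroperoxide open the oxetane at C3 in a 5-exo displacement with inversion, the same stereochemical event as in step 8. This gives 20 together with 2-[(3S,5R)-3,5-dimethyl-5-[(2R)-2-methyl-8-phenyloctyl]-1,2-dioxolan-3-yl]ethanol F3, from which 20 is separated by chromatography.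

**Step 8.**
- **Risk.** Ionisation at C3 ahead of attack would erode the inversion. Proton loss from the incipient cation, capture of the activated oxetane by the product hydroxyl, or acid-promoted addition of H2O2 to the C5 alkene would lower the yield.
- **Fallback.** It sets out from bromide 8 and comes back at 18, giving up the control at C3. 3-Methylbut-3-en-1-ol would be doubly lithiated (n-BuLi, TMEDA), transmetalated with ZnBr2 and coupled with 8 under Pd(PPh3)4 (Negishi coupling; both ends of the 2-substituted allyl unit give the same product). This gives (7R)-7-methyl-3,5-dimethylidene-13-phenyltridecan-1-ol F4. One Co(acac)2/O2/Et3SiH reaction on both 1,1-disubstituted alkenes would give (7R)-3,5,7-trimethyl-13-phenyl-3,5-bis[(triethylsilyl)peroxy]tridecan-1-ol F5 as four C3/C5 isomers. HF·pyridine would give (7R)-3,5-dihydroperoxy-3,5,7-trimethyl-13-phenyltridecan-1-ol F6 as the four-isomer mixture. 18 would then have to be isolated from it by preparative HPLC, statistically about a quarter of the material.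

**Step 10 (with the separation in step 11).**
- **Risk.** There is no facial selectivity in the trapping of the C5 radical, so about half of the material is the wrong epimer, and the acyclic epimers may co-elute.
- **Fallback.** It sets out from 17 and comes back at 20, moving the separation from the chain to the ring. The epimer pair 17 would be desilylated with HF·pyridine and carried on without separation, as 18 together with (3S,5R,7R)-3,5-dihydroperoxy-3,5,7-trimethyl-13-phenyltridecan-1-ol F7, and the mixture would be treated with Pb(OAc)4 as in step 12. 20 would then be separated from 2-[(3S,5R)-3,5-dimethyl-5-[(2R)-2-methyl-8-phenyloctyl]-1,2-dioxolan-3-yl]ethanol F3, the two being ring diastereomers that differ in shape and polarity far more than the open-chain pair.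

**Step 7.**
- **Risk.** Ring expansion of the hindered epoxide may be slow, so that opening of 13 by tert-butoxide or iodide competes during the long heating.
- **Fallback.** It sets out from epoxide 13 (isolated after the room-temperature stage) and comes back at 14, building C1 as a hydroxymethyl group and closing the oxetane from a 1,3-diol. Copper-catalysed opening of 13 with (i-PrO)Me2SiCH2MgCl (CuI cat., THF) would give (3S,7R)-1-[dimethyl(propan-2-yloxy)silyl]-3,7-dimethyl-5-methylidene-13-phenyltridecan-3-ol F8. Tamao oxidation (H2O2, KF, KHCO3, THF/MeOH) would give (3S,7R)-3,7-dimethyl-5-methylidene-13-phenyltridecane-1,3-diol F9. Selective sulfonylation of the primary hydroxyl (TsCl, pyridine) would give (3S,7R)-3-hydroxy-3,7-dimethyl-5-methylidene-13-phenyltridecyl 4-methylbenzenesulfonate F10, and KOtBu in THF would close it to 14 by 4-exo-tet displacement with C3 untouched.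

## Further compounds

F1 | step 12 | triethyl({(4R)-2,4-dimethyl-1-[(2R)-2-methyloxetan-2-yl]-10-phenyldecan-2-yl}peroxy)silane (both C2 epimers) | C1C[C@](O1)(C)CC(C)(OO[Si](CC)(CC)CC)C[C@H](C)CCCCCCc2ccccc2
F2 | step 12 | (4R)-2,4-dimethyl-1-[(2R)-2-methyloxetan-2-yl]-10-phenyldecan-2-yl hydroperoxide (both C2 epimers) | C1C[C@](O1)(C)CC(C)(OO)C[C@H](C)CCCCCCc2ccccc2
F3 | step 12 | 2-[(3S,5R)-3,5-dimethyl-5-[(2R)-2-methyl-8-phenyloctyl]-1,2-dioxolan-3-yl]ethanol | OCC[C@@]1(C)C[C@@](C)(C[C@H](C)CCCCCCc2ccccc2)OO1
F4 | step 8 | (7R)-7-methyl-3,5-dimethylidene-13-phenyltridecan-1-ol | OCCC(=C)CC(=C)C[C@H](C)CCCCCCc1ccccc1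
F5 | step 8 | (7R)-3,5,7-trimethyl-13-phenyl-3,5-bis[(triethylsilyl)peroxy]tridecan-1-ol (four C3/C5 isomers) | OCCC(C)(OO[Si](CC)(CC)CC)CC(C)(OO[Si](CC)(CC)CC)C[C@H](C)CCCCCCc1ccccc1
F6 | step 8 | (7R)-3,5-dihydroperoxy-3,5,7-trimethyl-13-phenyltridecan-1-ol (four C3/C5 isomers) | OCCC(C)(OO)CC(C)(OO)C[C@H](C)CCCCCCc1ccccc1
F7 | step 10 | (3S,5R,7R)-3,5-dihydroperoxy-3,5,7-trimethyl-13-phenyltridecan-1-ol | OCC[C@@](OO)(C)C[C@@](C)(C[C@H](C)CCCCCCc1ccccc1)OO
F8 | step 7 | (3S,7R)-1-[dimethyl(propan-2-yloxy)silyl]-3,7-dimethyl-5-methylidene-13-phenyltridecan-3-ol | CC(C)O[Si](C)(C)CC[C@](O)(C)CC(=C)C[C@H](C)CCCCCCc1ccccc1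
F9 | step 7 | (3S,7R)-3,7-dimethyl-5-methylidene-13-phenyltridecane-1,3-diol | OCC[C@](O)(C)CC(=C)C[C@H](C)CCCCCCc1ccccc1
F10 | step 7 | (3S,7R)-3-hydroxy-3,7-dimethyl-5-methylidene-13-phenyltridecyl 4-methylbenzenesulfonate | Cc1ccc(cc1)S(=O)(=O)OCC[C@](O)(C)CC(=C)C[C@H](C)CCCCCCc1ccccc1
A1 | alternative 1 | tert-butyl{2-[(3S,5S)-3,5-dimethyl-5-[(2R)-2-methyl-8-phenyloctyl]-1,2-dioxolan-3-yl]ethoxy}diphenylsilane | CC(C)(C)[Si](c1ccccc1)(c1ccccc1)OCC[C@@]1(C)C[C@](C)(C[C@H](C)CCCCCCc2ccccc2)OO1
A2 | alternative 1 | triethyl{[(4R)-2-methoxy-4-methyl-10-phenyldecan-2-yl]peroxy}silane (both C2 epimers) | COC(C)(C[C@H](C)CCCCCCc1ccccc1)OO[Si](CC)(CC)CC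
A3 | alternative 1 | tert-butyl[(3-methylbut-3-en-1-yl)oxy]diphenylsilane | C=C(C)CCO[Si](c1ccccc1)(c1ccccc1)C(C)(C)C
A4 | alternative 2 | (5S)-3,5-dimethyl-5-[(2R)-2-methyl-8-phenyloctyl]-1,2-dioxolan-3-ol (C3 anomers) | CC1(O)C[C@](C)(C[C@H](C)CCCCCCc2ccccc2)OO1
A5 | alternative 2 | (3E,6R)-4,6-dimethyl-12-phenyldodec-3-en-2-one | CC(=O)/C=C(\C)C[C@H](C)CCCCCCc1ccccc1
A6 | alternative 3 | 2-[(3S,5S)-5-(iodomethyl)-3-methyl-5-[(2R)-2-methyl-8-phenyloctyl]-1,2-dioxolan-3-yl]ethanol | OCC[C@@]1(C)C[C@](CI)(C[C@H](C)CCCCCCc2ccccc2)OO1
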